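The two C–Br bonds of ring B, C3'–Br and C5'–Br, are made last. Ring B carries its free hydroxyl on C6' and the ether oxygen on C1', so C3' (para) and C5' (ortho) are the carbons this hydroxyl activates. Ring A (C1 OMe, C2 ether O, C3–C5 Br, C6 H) passes through as an unreactive O-methylated tribromo ring. One bromoperoxidase-type bromination of 2-(2,3,4-tribromo-6-methoxyphenoxy)phenol should therefore set both C–Br bonds. That precursor is assembled from tribromoguaiacol and 2-fluorobenzaldehyde by SNAr and Baeyer–Villiger oxidation, and BBr3 demethylation of ring A ends the route.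

Key step: step 4

Remark: the target has no stereocentre and no isolable axis, so it is a single achiral species and no step has to control configuration.

Locants: ring A is C1 (OH or OMe), C2 (ether O), C3–C5 (Br), C6 (H). Ring B is C1' (ether O), C2' (H), C3' (Br), C4' (H), C5' (Br), C6' (OH).

Step 1
Reactants: 1 guaiacol (2-methoxyphenol)
Product: 2 2,3,4-tribromo-6-methoxyphenol (4,5,6-tribromoguaiacol)
Conditions: Br2 (3.05 equiv), AcOH, 15 °C → 40 °C
Reagents that add atoms: bromine, BrBr
Why: Electrophilic aromatic bromination in which the hydroxyl sends bromine to its para and ortho carbons and the methoxy group sends the third bromine to its own para carbon, so that either possible dibromo intermediate converges on the 4,5,6-tribromo pattern, while the last C–H (ortho to OMe on a ring with three bromines) should resist a fourth substitution at this stoichiometry.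

Step 2
Reactants: 2 2,3,4-tribromo-6-methoxyphenol; 3 2-fluorobenzaldehyde
Product: 4 2-(2,3,4-tribromo-6-methoxyphenoxy)benzaldehyde
Conditions: K2CO3 (1.5 equiv), 3 (1.3 equiv), DMAc, 120 °C
Reagents that add atoms: none
Why: Nucleophilic aromatic substitution (addition–elimination through a Meisenheimer adduct) of the phenoxide of 2 at the C–F carbon activated by the ortho formyl group, which should tolerate carbonate because the aldehyde cannot enolise and the unactivated C–Br bonds do not compete with the C–F bond.

Step 3
Reactants: 4 2-(2,3,4-tribromo-6-methoxyphenoxy)benzaldehyde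
Product: 6 2-(2,3,4-tribromo-6-methoxyphenoxy)phenol, via aryl formate 5 (not isolated)
Conditions: mCPBA (1.4 equiv), DCM, 0 °C → rt; then Et3N (cat.), MeOH, rt
Reagents that add atoms: meta-chloroperoxybenzoic acid (mCPBA), O=C(OO)c1cccc(Cl)c1
Why: Baeyer–Villiger oxidation of an aryl aldehyde (Dakin-type sequence), in which the Criegee adduct should rearrange by migration of ring B because the ortho aryloxy oxygen donates into that ring, and the crude aryl formate, washed free of acid, is cleaved by base-catalysed methanolysis while the aryl bromides, the methyl ether and the diaryl ether are inert to peracid.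

Step 4
Reactants: 6 2-(2,3,4-tribromo-6-methoxyphenoxy)phenol
Product: 7 2,4-dibromo-6-(2,3,4-tribromo-6-methoxyphenoxy)phenol
Conditions: NH4VO3 (5 mol%), 48% aq HBr (2.5 equiv), 30% aq H2O2 (2.05 equiv, slow addition), MeCN–H2O, 0 °C → rt
Reagents that add atoms: hydrobromic acid, Br
Why: Peroxovanadate formed from vanadate and H2O2 oxidises bromide to an electrophilic bromine(+1) species (HOBr/Br2), which should substitute ring B of 6 first at C3' (para to the C6' hydroxyl) and then at C5' (ortho to it) via arenium ions stabilised by the phenolic oxygen. The closest known reaction type is the vanadium-haloperoxidase-mimetic oxidative bromination of phenols, which has the same outcome as ortho/para dibromination of a phenol with N-bromosuccinimide. No ring is closed and no stereocentre is created, so neither a mode of closure nor a controlling element arises. Selectivity between the rings is required and rests on the free hydroxyl of ring B set against ring A, an anisole whose only C–H (C6) sits on a ring already bearing three bromines. Selectivity within ring B rests on the same hydroxyl, since C2' and C4' are activated only by the bridging oxygen, whose lone pair is shared with the electron-poor ring A. Hydrogen peroxide is the limiting reagent at two equivalents and is added slowly, so that no more than two electrophile equivalents are formed.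

Step 5
Reactants: 7 2,4-dibromo-6-(2,3,4-tribromo-6-methoxyphenoxy)phenol
Product: 8 3,4,5-tribromo-2-(3,5-dibromo-2-hydroxyphenoxy)phenol
Conditions: BBr3 (3 equiv), DCM, −78 °C → rt; then H2O
Reagents that add atoms: none
Why: Lewis-acid cleavage of an aryl methyl ether with boron tribromide, in which boron binds the methoxy oxygen and bromide attacks the methyl carbon in an SN2 step, whereas the diaryl ether offers no sp3 carbon and the aryl C–Br bonds are inert, and aqueous work-up hydrolyses the aryl borates to the two free phenols.

Compound list
1 | guaiacol (2-methoxyphenol) | COc1ccccc1O | starting material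
2 | 2,3,4-tribromo-6-methoxyphenol (4,5,6-tribromoguaiacol) | COc1cc(Br)c(Br)c(Br)c1O | intermediate
3 | 2-fluorobenzaldehyde | O=Cc1ccccc1F | starting material
4 | 2-(2,3,4-tribromo-6-methoxyphenoxy)benzaldehyde | COc1cc(Br)c(Br)c(Br)c1Oc1ccccc1C=O | intermediate
5 | 2-(2,3,4-tribromo-6-methoxyphenoxy)phenyl formate | COc1cc(Br)c(Br)c(Br)c1Oc1ccccc1OC=O | intermediate
6 | 2-(2,3,4-tribromo-6-methoxyphenoxy)phenol | COc1cc(Br)c(Br)c(Br)c1Oc1ccccc1O | intermediate
7 | 2,4-dibromo-6-(2,3,4-tribromo-6-methoxyphenoxy)phenol | COc1cc(Br)c(Br)c(Br)c1Oc1cc(Br)cc(Br)c1O | intermediate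
8 | 3,4,5-tribromo-2-(3,5-dibromo-2-hydroxyphenoxy)phenol | Oc1cc(Br)c(Br)c(Br)c1Oc1cc(Br)cc(Br)c1O | target

Total step count: 5
Longest linear sequence: 5 steps (1 → 2 → 4 → 6 → 7 → 8)

Steps most likely to fail

Step 4. Ring or site discrimination may be incomplete: a further substitution could occur at C6 of ring A or para to the bridging oxygen, or peroxide could oxidise the electron-rich phenol in competition with bromination. The fallback sets out from 2 and returns at 7, and brings the para bromine of ring B in with the building block. The phenoxide of 2 is condensed with 4-bromo-2-fluorobenzaldehyde (K2CO3, DMAc, 110 °C; SNAr at the C–F carbon ortho to the formyl group) to give 4-bromo-2-(2,3,4-tribromo-6-methoxyphenoxy)benzaldehyde F1. Baeyer–Villiger oxidation (mCPBA, DCM) should give 4-bromo-2-(2,3,4-tribromo-6-methoxyphenoxy)phenyl formate F2 (not isolated), and methanolysis (MeOH, cat. Et3N) should give 4-bromo-2-(2,3,4-tribromo-6-methoxyphenoxy)phenol F3. One equivalent of N-bromosuccinimide with catalytic diisopropylamine in DCM at 0 °C then finds a single hydroxyl-activated site, C5', and should deliver 7.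

Step 2. Substitution by a weakly nucleophilic, doubly ortho-substituted phenoxide may be slow, with degradation of the aldehyde at the temperature required. The fallback sets out from 2 and returns at 6, and uses a more electrophilic partner. 1-Fluoro-2-nitrobenzene (K2CO3, DMF, 80 °C) should give 1,2,3-tribromo-5-methoxy-4-(2-nitrophenoxy)benzene F4. Iron powder in AcOH/EtOH at 70 °C reduces the nitro group without touching the aryl bromides and gives 2-(2,3,4-tribromo-6-methoxyphenoxy)aniline F5. Diazotisation (NaNO2, aq H2SO4/AcOH, 0 °C) gives 2-(2,3,4-tribromo-6-methoxyphenoxy)benzenediazonium hydrogensulfate F6 (not isolated), which is run into boiling dilute H2SO4 under toluene to give 6. This stays a fallback because an aryl cation next to a 2-methoxyaryloxy group may also be captured by the methoxy oxygen.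

Step 3. Hydride may migrate instead of ring B in the Criegee adduct, which would lead to a carboxylic acid and not to the formate. The fallback sets out from 2 and returns at 6, and replaces the aldehyde by a methyl ketone, in which aryl migration has no hydride competitor. 1-(2-Fluorophenyl)ethanone (K2CO3, DMAc, 130 °C) should give 1-[2-(2,3,4-tribromo-6-methoxyphenoxy)phenyl]ethanone F7. Baeyer–Villiger oxidation (mCPBA, cat. TFA, DCM, rt) should give 2-(2,3,4-tribromo-6-methoxyphenoxy)phenyl acetate F8. Methanolysis (K2CO3 0.2 equiv, MeOH, rt) then gives 6.

Further compounds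
F1 | step 4 | 4-bromo-2-(2,3,4-tribromo-6-methoxyphenoxy)benzaldehyde | COc1cc(Br)c(Br)c(Br)c1Oc1cc(Br)ccc1C=O
F2 | step 4 | 4-bromo-2-(2,3,4-tribromo-6-methoxyphenoxy)phenyl formate | COc1cc(Br)c(Br)c(Br)c1Oc1cc(Br)ccc1OC=O
F3 | step 4 | 4-bromo-2-(2,3,4-tribromo-6-methoxyphenoxy)phenol | COc1cc(Br)c(Br)c(Br)c1Oc1cc(Br)ccc1O
F4 | step 2 | 1,2,3-tribromo-5-methoxy-4-(2-nitrophenoxy)benzene | COc1cc(Br)c(Br)c(Br)c1Oc1ccccc1[N+](=O)[O-]
F5 | step 2 | 2-(2,3,4-tribromo-6-methoxyphenoxy)aniline | COc1cc(Br)c(Br)c(Br)c1Oc1ccccc1N
F6 | step 2 | 2-(2,3,4-tribromo-6-methoxyphenoxy)benzenediazonium hydrogensulfate | COc1cc(Br)c(Br)c(Br)c1Oc1ccccc1[N+]#N.OS(=O)(=O)[O-]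
F7 | step 3 | 1-[2-(2,3,4-tribromo-6-methoxyphenoxy)phenyl]ethanone | COc1cc(Br)c(Br)c(Br)c1Oc1ccccc1C(C)=O
F8 | step 3 | 2-(2,3,4-tribromo-6-methoxyphenoxy)phenyl acetate | COc1cc(Br)c(Br)c(Br)c1Oc1ccccc1OC(C)=O
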